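The earlier runs and the new flask are calculated with constants of no real substance, noise included.

| flask | Q | Z | remark | time |
|---|---|---|---|---|
| dawn | 0.10 M | 1.7 equiv | run made earlier |  |
| noon | 0.10 M | 2.6 equiv | run made earlier |  |
| winter | 0.20 M | 1.2 equiv | run made earlier |  |
| flask | 0.10 M | 1.20 equiv |  | 8.0 min |

| run | time / min | J / % | X / % |
|---|---|---|---|
| dawn | 1.00 | 10.1 | 8.9 |
| dawn | 2.00 | 25.5 | 22.8 |
| dawn | 3.00 | 39.9 | 36.4 |
| dawn | 4.00 | 53.8 | 50.8 |
| dawn | 5.00 | 64.6 | 61.2 |
| noon | 1.00 | 12.2 | 11.3 |
| noon | 2.00 | 27.3 | 24.7 |
| noon | 3.00 | 42.6 | 37.3 |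
| noon | 4.00 | 57.0 | 51.9 |
| noon | 5.00 | 67.7 | 63.3 |
| winter | 0.417 | 2.8 | 2.4 |
| winter | 1.33 | 10.2 | 7.8 |
| winter | 2.00 | 13.5 | 9.9 |
| winter | 3.00 | 20.0 | 18.9 |
| winter | 5.00 | 35.3 | 34.0 |

(each reading ± 1 percentage point)

- what is said of J includes X
- Q, X is a solid; its amount is given per volume of the solution
- at the start none of Q is in solution
- D is what Q becomes in solution
- D means what is dissolved; the solid is not counted in it

- J and X together at 8.0 min, in percent of the Q charged
- concentration of D in solution at 8.0 min, in percent of saturation

1. Every Q charged stands at any moment as solid, as D, as J, or in a form these readings do not show. So once the solid has ended, the D then present is what I count as J's remaining gain.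

2. In the dawn run J grows at 0.0146 M/min between 1.00 min and 4.00 min. A line of that slope drawn from the start stands 4.47% of the Q charged above the first reading, a lag of 0.307 min. I call this gap, read from scattered readings, the hold-up, and I take it as the D standing between solid and J in a quasi-steady state.

3. Now the question turned round. For the dawn charge to reach J in full with its solid ended at 5.00 min, the missing share would have to sit in D, which asks for a lag of 2.43 min. The readings show a much shorter lag.

4. The last dawn step gives 0.0108 M/min, slower than the line, and I read that as the solid ending. Crediting the dawn run with the hold-up gives my estimate of 69.1%. The flask has the same Q as the dawn run and less Z, but the noon run, with more Z than the dawn run, flows at 0.0149 M/min, like the dawn line, so I carry the dawn line over to the flask. I expect the flask between 64.6% and 69.1%, with D below the hold-up, which I take to be a few percent of saturation.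

5. The forecast, which differs from my reckoning, says 86% (79% to 92%) for J and X together and 30% (18% to 45%) of saturation for D, reasoning that “solid Q holds D at saturation”.

6. The flask gives 64.6% for J and X together, with D at 1.36% of saturation.

    Q ⇌ D, rate k1*(cs1 - [D]) while solid is left; crystals form when [D] > cs1 (solubility = 0.0700 M, k = 0.00351 /s)
    D + Z ⇌ J (K = 59.0 /M, k = 0.770 /M/s)
    X ⇌ J, rate k3*(cs3 - [J]) while solid is left; crystals form when [J] > cs3 (solubility = 3.10 mM, k = 0.912 /s)
    2 Q → G (k = 0.0264 /M/s)

At 8.00 min, 34.5% of the Q charged stands in the flask as G, each G holding two Q. At 4.00 min the flask holds 4.88% as D, against the hold-up of 4.47%. Taking the hold-up off the dawn flow line gives 24.7% for the same flask read at 2.0 min, and that flask gives 24.6%.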